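If I wanted the end of Tuesday's and Wednesday's flasks without fitting a rate, I needed one number from the earlier runs.

| setting | ash | birch | cedar | Tuesday's | Wednesday's |
|---|---|---|---|---|---|
| substrate | 0.14 M | 0.14 M | 0.14 M | 0.14 M | 0.14 M |
| coupling partner | 0.10 M | 0.091 M | 0.090 M | 0.120 M | 0.0840 M |
| remark | run made earlier | run made earlier | run made earlier |  |  |
| time |  |  |  | 8.0 h | 8.0 h |

| run | time / h | target / % | substrate / % |
|---|---|---|---|
| ash | 1.00 | 38.2 | 42.6 |
| ash | 2.50 | 53.6 | 32.4 |
| ash | 3.00 | 55.4 | 31.1 |
| ash | 5.00 | 57.3 | 30.0 |
| ash | 6.00 | 57.1 | 29.0 |
| birch | 0.500 | 20.6 | 57.2 |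
| birch | 1.33 | 41.7 | 43.5 |
| birch | 2.50 | 50.1 | 38.0 |
| birch | 4.00 | 51.8 | 35.8 |
| birch | 6.00 | 52.1 | 35.2 |
| cedar | 1.00 | 36.0 | 46.8 |
| cedar | 2.50 | 49.2 | 38.2 |
| cedar | 3.00 | 49.9 | 37.4 |
| cedar | 5.00 | 51.7 | 36.0 |
| cedar | 6.00 | 51.7 | 36.0 |

(standard deviation of a reading: 0.3 percentage points)

- what was read earlier has a scatter of 0.3 percentage points, one standard deviation
- on the list of suspects stand: substrate + coupling partner <-> intermediate; intermediate <-> target + released group; intermediate -> side product

* the winner by amount of target, in percent of the substrate charged; "neither" if no more than 2 percentage points parts them (Tuesday's / Wednesday's / neither)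
* how much target is there at the end, in percent of the substrate charged: Tuesday's
* how much target is there at the end, in percent of the substrate charged: Wednesday's

The substrate readings stopped near what the charge of coupling partner leaves free: 29.0 % against 28.6 % in the ash run, and 36.0 % against 35.7 % in the cedar run. So I took the coupling partner as the limiting reagent and the coupling step as finished. The ash target read 57.3 % after 5.00 h and 57.1 % after 6.00 h, so I expected the longer time to add little.

The ash run gave 0.799 for the target share, the target at the end per partner charged, both counted against the substrate charged. My first way multiplied this share by each charge, giving 68.5 % for Tuesday's flask and 48.0 % for Wednesday's.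

My second way drew a straight line through the cedar and ash ends, which gave 67.9 % for Tuesday's flask. The two ways parted by 0.60 percentage points. But Tuesday's charge lies beyond the ash run by twice the gap between the two runs, so the line stretches a difference of two readings into an uncertainty of about 0.85 points, and the parting was smaller than that. The line was the weaker way, so I kept the share, with Tuesday's ahead by 21 points.

The forecast named Tuesday's, with 68 % and 48 %, and noted that “released-group buildup could trim it slightly”.

The flasks gave 66.7 % for Tuesday's and 47.9 % for Wednesday's, so Tuesday's won.

    substrate + coupling partner ⇌ intermediate (K = 33.0 M⁻¹, k = 0.00770 M⁻¹ s⁻¹)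
    intermediate ⇌ target + released group (K = 6.90 M, k = 6.20 × 10⁻⁴ s⁻¹)
    intermediate → side product (k = 1.30 × 10⁻⁴ s⁻¹)

In Wednesday's flask the intermediate had a forward half-life of 0.31 h toward target, shorter than its 1.5 h toward side product, which splits 0.829 of it to target. Read back from the results, the target share stood at 0.798 in Wednesday's flask and 0.778 in Tuesday's. In a flask like Wednesday's with 0.050 M of coupling partner, the share of 0.799 gives 28.6 %, and that flask held 28.9 %.

The data are simulated on assumed constants; noise was put on by code.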